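At early times the zeta flask loses electrophile quickly, and its first reading, taken with one nucleophile used per electrophile lost, gives a first-step constant of 0.0205 M⁻¹ s⁻¹.

| flask | electrophile | nucleophile | free base | remark | time |
|---|---|---|---|---|---|
| zeta | 0.062 M | 0.046 M | 0.0744 M | run made earlier |  |
| ochre | 0.062 M | 0.0682 M | 0.190 M |  | 1.0 h |
| teal | 0.062 M | 0.0682 M | 0.0740 M |  | 1.0 h |

zeta run (percent of the electrophile charged)

| time / min | electrophile / % | target / % | over-reaction product / % |
|---|---|---|---|
| 4.00 | 82 | 16 | 4 |
| 8.00 | 71 | 23 | 3 |
| 10.0 | 63 | 26 | 7 |
| 15.0 | 56 | 29 | 15 |
| 20.0 | 52 | 31 | 18 |

(scatter of a reading: 2 percentage points)

- what was read earlier has a scatter of 2 percentage points, one standard deviation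
- no earlier run changes the charge of free base; that part of a forecast is a guess

I read the same constant a second way, from the fall of electrophile between 10.0 min and 20.0 min, and for that I need [nucleophile] at 15.0 min. If each over-reaction product holds a second nucleophile, [nucleophile] is down to 9.42 mM and the constant climbs to 0.0340 M⁻¹ s⁻¹, but if it holds none, [nucleophile] is 0.0187 M and the constant is 0.0171 M⁻¹ s⁻¹, which stays near the early value. The scatter blurs this, so it is a lean and not a proof, yet I drop the count that makes a constant grow. I suppose instead that free base takes up one acid set free per electrophile lost and enters each over-reaction product once, which puts [free base] in zeta at 15.0 min at 0.0378 M. Over the same stretch the readings give 0.0167 M⁻¹ s⁻¹ for the fraction of target lost per minute divided by [free base], the over-reaction constant. Target then decays pseudo-first-order, with a half-life of ln(2) over that constant times [free base]. No earlier run changes the free base, so this is a guess.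

1. which of these there is most of at the end, counted by the electrophile in it, ochre (over-reaction product / target / electrophile)
2. which of these there is most of at the end, counted by the electrophile in it, teal (over-reaction product / target / electrophile)
3. how much there is at the end of the one of these that leads, in percent of the electrophile charged: ochre
4. how much there is at the end of the one of these that leads, in percent of the electrophile charged: teal

Once the electrophile has reacted, my count leaves 0.128 M of free base in ochre and 0.0120 M in teal, before any free base has entered over-reaction product. If a further amount equal to the electrophile charged enters over-reaction product, ochre still keeps 0.0660 M by my count, so target's half-life in ochre is still 10.5 min, shorter than the 1.0 h of the run. In teal the 0.0120 M gives a half-life of 57.6 min, about as long as the run, and by my count that half-life lengthens as this free base enters over-reaction product. So I commit to over-reaction product leading in ochre and target leading in teal. The forecast gives over-reaction product at 44 % for ochre and over-reaction product at 36 % for teal, holding that “the over-reaction product is probably target + a second nucleophile”, and on teal I differ from it.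

The flask gives over-reaction product at 82.6 % in ochre and target at 45.6 % in teal.

    electrophile + nucleophile → acid set free + target (k = 0.0210 M⁻¹ s⁻¹)
    nucleophile + acid set free ⇌ protonated nucleophile, settled at all times (K = 890 M⁻¹)
    acid set free + free base ⇌ salt of the base, settled at all times (K = 25000 M⁻¹)
    free base + target → over-reaction product (k = 0.0170 M⁻¹ s⁻¹)

At 1.00 h teal holds 4.34 % of its free base, which puts target's half-life at 3.58 h, longer than the run. The neighbouring flask, like ochre but with 0.15 M of electrophile, holds 29.4 % of its free base at 1.00 h, which gives a half-life of 12.4 min, shorter than the run, and its target stands at 1.39 %.

The numbers in the tables are simulated from invented constants; the scatter is artificial.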